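**Strategy.** The cyclohexene ring (numbered as 7-oxabicyclo[4.1.0]hept-4-ene: C1 quaternary, C2 carbinol, C3 benzoate carbon, C4=C5, C6 epoxide CH) is cut into two penta-1,4-dien-3-ols. The key step exploits the cis-1,4 pair of allylic C–O bonds at C6 and C3 that flank C4=C5. A temporary diisopropylsilylene ties these two oxygens in an acyclic bis(pentadienyloxy)silane. A tandem double ring-closing metathesis of this tetraene forms C4=C5 and C1=C2 (the later C1–C2 bond) in one operation and gives a bridged cyclohexa-1,4-diene. A singlet-oxygen ene reaction, a directed epoxidation and a Payne rearrangement then turn the C1 methyl group into the epoxide and the CH2O arm.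

Key step: step 4

Remark 1: locants C1–C6 in the text are those of the target core defined above.
Remark 2 (assumption): the lipase is taken to follow the usual size rule for secondary alcohols (isopropenyl large, vinyl medium), so the (R)-alcohol is acylated and the (S)-alcohol is recovered.

Step 1
Reactants: 1 methacrolein; 2 vinylmagnesium bromide
Product: 3 (±)-2-methylpenta-1,4-dien-3-ol
Conditions: THF, −78 °C → 0 °C; then H2O
Reagents that add atoms: none
Why: Grignard 1,2-addition of the vinyl reagent to the enal carbonyl should give the racemic bis-allylic alcohol, with no stereocontrol needed at this stage.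

Step 2
Reactants: 3 (±)-2-methylpenta-1,4-dien-3-ol
Product: 4 (3S)-2-methylpenta-1,4-dien-3-ol
Conditions: Candida antarctica lipase B (immobilised), vinyl acetate, MTBE, 30 °C, stopped just past half conversion
Reagents that add atoms: none
Why: Lipase-catalysed kinetic resolution by enantioselective transesterification should acylate the (R)-alcohol and leave the (S)-alcohol, whose carbinol carbon becomes C6 of the target.

Step 3
Reactants: 4 (3S)-2-methylpenta-1,4-dien-3-ol; 5 penta-1,4-dien-3-ol
Product: 7 {[(3S)-2-methylpenta-1,4-dien-3-yl]oxy}(penta-1,4-dien-3-yloxy)di(propan-2-yl)silane, via chlorosilane 6 (not isolated)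
Conditions: iPr2SiCl2, imidazole, CH2Cl2, 0 °C; then 5, imidazole, 0 °C → rt
Reagents that add atoms: dichlorodi(propan-2-yl)silane, CC(C)[Si](Cl)(Cl)C(C)C
Why: Stepwise substitution at silicon (silyl ether formation) should silylate the chiral alcohol first and cap the monochlorosilane with the second alcohol, giving the unsymmetrical bis(alkoxy)silane without touching the stereocentre.

Step 4
Reactants: 7 {[(3S)-2-methylpenta-1,4-dien-3-yl]oxy}(penta-1,4-dien-3-yloxy)di(propan-2-yl)silane
Product: 9 (1R,5S)-6-methyl-3,3-di(propan-2-yl)-2,4-dioxa-3-silabicyclo[3.2.2]nona-6,8-diene, via dioxasilepine 8 (not isolated)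
Conditions: second-generation Grubbs catalyst (10 mol%), toluene (2 mM), 80 °C, Ar purge
Reagents that add atoms: none
Why: Olefin metathesis through ruthenium alkylidene/metallacyclobutane intermediates: the catalyst loads on a monosubstituted vinyl group, closure between the vinyl group on C6 and one vinyl group of the pentadienyl half forms C4=C5 in dioxasilepine 8, and the alkylidene then generated on the remaining vinyl group engages the isopropenyl group to form C1=C2, each event releasing ethene. The closest known reaction type is the temporary silicon-tethered ring-closing metathesis of bis(allyloxy)silanes, run here twice in tandem on one tether. Ring closures: first the seven-membered 1,3,2-dioxasilepine by ring-closing metathesis of two terminal alkenes, then the six-membered carbocycle (which is at the same time a second seven-membered silaketal ring, hence the bicyclo[3.2.2] frame) by ring-closing metathesis of a 1,1-disubstituted alkene onto a vinyl group. The only new stereocentre is C3: the first closure picks one of the two diastereotopic vinyl groups of the pentadienyl half under control of C6 through the tether, the cis-4,7-disubstituted ring should be preferred, only that isomer can close the second ring, and reversibility of the first closure under ethene returns the trans isomer to the pool. The step needs ring closure to win over oligomerisation and the isopropenyl group to react only in the final ring-closing event; high dilution, removal of ethene and three more reactive vinyl groups for initiation secure this.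

Step 5
Reactants: 9 (1R,5S)-6-methyl-3,3-di(propan-2-yl)-2,4-dioxa-3-silabicyclo[3.2.2]nona-6,8-diene
Product: 11 (1R,5S,6S,7S)-3,3-di(propan-2-yl)spiro[2,4-dioxa-3-silabicyclo[3.2.2]non-8-ene-6,2'-oxirane]-7-ol (epoxide O and OH both anti to the O–Si–O bridge), via hydroperoxide 10 (not isolated)
Conditions: O2, hν (visible), tetraphenylporphyrin (cat.), Ti(OiPr)4 (10 mol%), CH2Cl2, 0 °C
Reagents that add atoms: dioxygen, O=O
Why: A Schenck ene reaction of singlet oxygen on the trisubstituted alkene, from the face anti to the silaketal bridge and with only the methyl hydrogens geometrically available, should set the C2 oxygen and leave an exocyclic methylene, after which Ti(OiPr)4 transfers the peroxide oxygen to that allylic-alcohol alkene on the face of the C2 oxygen (hydroxyl-directed epoxidation) and sets the spiro centre C1.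

Step 6
Reactants: 11 (1R,5S,6S,7S)-3,3-di(propan-2-yl)spiro[2,4-dioxa-3-silabicyclo[3.2.2]non-8-ene-6,2'-oxirane]-7-ol
Product: 12 (1R,5S,6S,7S)-7-[(4-methoxyphenyl)methoxy]-3,3-di(propan-2-yl)spiro[2,4-dioxa-3-silabicyclo[3.2.2]non-8-ene-6,2'-oxirane]
Conditions: NaH, 4-methoxybenzyl chloride, Bu4NI (cat.), DMF, 0 °C → rt
Reagents that add atoms: 4-methoxybenzyl chloride, COc1ccc(CCl)cc1
Why: Williamson etherification should cap the C2 oxygen, which lies syn to the epoxide oxygen and so cannot open it, and this keeps C2–O out of the epoxide migration that follows.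

Step 7
Reactants: 12 (1R,5S,6S,7S)-7-[(4-methoxyphenyl)methoxy]-3,3-di(propan-2-yl)spiro[2,4-dioxa-3-silabicyclo[3.2.2]non-8-ene-6,2'-oxirane]
Product: 14 [(1S,2S,3R,6S)-3-hydroxy-2-[(4-methoxyphenyl)methoxy]-7-oxabicyclo[4.1.0]hept-4-en-1-yl]methanol, via diol 13 (not isolated)
Conditions: TBAF, THF, 0 °C → rt; then aq NaOH (0.5 M, cat.), t-BuOH, rt
Reagents that add atoms: none
Why: Fluoride removes the silicon tether, and the freed C6 alkoxide should open the spiro epoxide at C1 anti to its C–O bond (Payne rearrangement, 3-exo-tet, inversion at C1), giving the more substituted C1–C6 epoxide and a primary alcohol as the thermodynamically preferred isomer.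

Step 8
Reactants: 14 [(1S,2S,3R,6S)-3-hydroxy-2-[(4-methoxyphenyl)methoxy]-7-oxabicyclo[4.1.0]hept-4-en-1-yl]methanol
Product: 15 [(1S,2S,3R,6S)-3-(benzoyloxy)-2-[(4-methoxyphenyl)methoxy]-7-oxabicyclo[4.1.0]hept-4-en-1-yl]methyl benzoate
Conditions: BzCl (2.5 equiv), Et3N, DMAP (cat.), CH2Cl2, 0 °C
Reagents that add atoms: benzoyl chloride, O=C(Cl)c1ccccc1
Why: DMAP-catalysed acylation should esterify the only two free hydroxyl groups (primary CH2OH and allylic C3–OH) without touching a stereocentre.

Step 9
Reactants: 15 [(1S,2S,3R,6S)-3-(benzoyloxy)-2-[(4-methoxyphenyl)methoxy]-7-oxabicyclo[4.1.0]hept-4-en-1-yl]methyl benzoate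
Product: 16 [(1R,2S,3R,6S)-3-(benzoyloxy)-2-hydroxy-7-oxabicyclo[4.1.0]hept-4-en-1-yl]methyl benzoate (CNP0192269.6)
Conditions: DDQ, CH2Cl2/pH 7 phosphate buffer, 0 °C → rt
Reagents that add atoms: none
Why: Oxidative cleavage of the 4-methoxybenzyl ether by DDQ (benzylic hydride abstraction, then hydrolysis) should free C2–OH under neutral conditions that avoid benzoyl migration and opening of the vinyl epoxide.

**Compound list**

1 | methacrolein (2-methylprop-2-enal) | CC(=C)C=O | starting material
2 | vinylmagnesium bromide | C=C[Mg]Br | starting material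
3 | (±)-2-methylpenta-1,4-dien-3-ol | CC(=C)C(O)C=C | intermediate
4 | (3S)-2-methylpenta-1,4-dien-3-ol | CC(=C)[C@@H](O)C=C | intermediate
5 | penta-1,4-dien-3-ol | C=CC(O)C=C | starting material
6 | chloro{[(3S)-2-methylpenta-1,4-dien-3-yl]oxy}di(propan-2-yl)silane | CC(=C)[C@@H](O[Si](Cl)(C(C)C)C(C)C)C=C | intermediate
7 | {[(3S)-2-methylpenta-1,4-dien-3-yl]oxy}(penta-1,4-dien-3-yloxy)di(propan-2-yl)silane | CC(=C)[C@@H](O[Si](C(C)C)(C(C)C)OC(C=C)C=C)C=C | intermediate
8 | (4S,7S)-7-ethenyl-4-(prop-1-en-2-yl)-2,2-di(propan-2-yl)-4,7-dihydro-1,3,2-dioxasilepine (cis) | CC(=C)[C@@H]1C=C[C@H](C=C)O[Si](C(C)C)(C(C)C)O1 | intermediate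
9 | (1R,5S)-6-methyl-3,3-di(propan-2-yl)-2,4-dioxa-3-silabicyclo[3.2.2]nona-6,8-diene | CC1=C[C@H]2C=C[C@@H]1O[Si](C(C)C)(C(C)C)O2 | intermediate
10 | (1R,5S,7R)-7-hydroperoxy-6-methylidene-3,3-di(propan-2-yl)-2,4-dioxa-3-silabicyclo[3.2.2]non-8-ene (OOH anti to the O–Si–O bridge) | C=C1[C@@H](OO)[C@H]2C=C[C@@H]1O[Si](C(C)C)(C(C)C)O2 | intermediate
11 | (1R,5S,6S,7S)-3,3-di(propan-2-yl)spiro[2,4-dioxa-3-silabicyclo[3.2.2]non-8-ene-6,2'-oxirane]-7-ol | C1O[C@]12[C@@H](O)[C@H]3C=C[C@@H]2O[Si](C(C)C)(C(C)C)O3 | intermediate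
12 | (1R,5S,6S,7S)-7-[(4-methoxyphenyl)methoxy]-3,3-di(propan-2-yl)spiro[2,4-dioxa-3-silabicyclo[3.2.2]non-8-ene-6,2'-oxirane] | C1O[C@]12[C@@H](OCc4ccc(OC)cc4)[C@H]3C=C[C@@H]2O[Si](C(C)C)(C(C)C)O3 | intermediate
13 | (3R,4S,5R,8S)-4-[(4-methoxyphenyl)methoxy]-1-oxaspiro[2.5]oct-6-ene-5,8-diol | C1O[C@]12[C@@H](OCc3ccc(OC)cc3)[C@H](O)C=C[C@@H]2O | intermediate
14 | [(1S,2S,3R,6S)-3-hydroxy-2-[(4-methoxyphenyl)methoxy]-7-oxabicyclo[4.1.0]hept-4-en-1-yl]methanol | OC[C@]12O[C@H]1C=C[C@@H](O)[C@@H]2OCc1ccc(OC)cc1 | intermediate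
15 | [(1S,2S,3R,6S)-3-(benzoyloxy)-2-[(4-methoxyphenyl)methoxy]-7-oxabicyclo[4.1.0]hept-4-en-1-yl]methyl benzoate | O=C(OC[C@]12O[C@H]1C=C[C@@H](OC(=O)c1ccccc1)[C@@H]2OCc1ccc(OC)cc1)c1ccccc1 | intermediate
16 | [(1R,2S,3R,6S)-3-(benzoyloxy)-2-hydroxy-7-oxabicyclo[4.1.0]hept-4-en-1-yl]methyl benzoate (CNP0192269.6) | O=C(OC[C@]12O[C@H]1C=C[C@@H](OC(=O)c1ccccc1)[C@@H]2O)c1ccccc1 | target

**Totals.** Total step count: 9. Longest linear sequence: 9 steps (from 1 and 2; compound 5 enters at step 3).

**Steps most likely to fail**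

Step 4 (key step). After the first closure the alkylidene may fail to reach the hindered isopropenyl group across the seven-membered ring, so the reaction could stall at the monocycle or drift into oligomers. The fallback makes the two bonds in separate closures and forms the carbocycle without a bridge. It sets out from 7: first-generation Grubbs catalyst (CH2Cl2, 40 °C), which leaves the 1,1-disubstituted alkene largely untouched, should give dioxasilepine 8, now isolated. TBAF/AcOH removes the tether to give (3S,6S,4Z)-2-methylocta-1,4,7-triene-3,6-diol F1. Second-generation Grubbs catalyst then closes the six-membered ring between the isopropenyl and vinyl ends held cis by the Z alkene, giving (1S,4R)-2-methylcyclohexa-2,5-diene-1,4-diol F2. Re-bridging the cis-1,4-diol with iPr2Si(OTf)2 and 2,6-lutidine comes back to the route at 9.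

Step 7. Substitution by the C6 alkoxide at the fully substituted C1 may be too slow, so that opening of the spiro epoxide at its CH2 by hydroxide, or decomposition, takes over. The fallback forms the C1–O bond by epoxidising a C1=C6 alkene instead. It sets out from diol 13, isolated after buffered desilylation of 12 (TBAF/AcOH). Silylation of the less hindered C3–OH (TBSCl, imidazole) gives (3R,4S,5R,8S)-5-[(tert-butyldimethylsilyl)oxy]-4-[(4-methoxyphenyl)methoxy]-1-oxaspiro[2.5]oct-6-en-8-ol F3. Dess–Martin oxidation gives (3S,4S,5R)-5-[(tert-butyldimethylsilyl)oxy]-4-[(4-methoxyphenyl)methoxy]-1-oxaspiro[2.5]oct-6-en-8-one F4. Wharton transposition (N2H4·H2O, AcOH cat., MeOH) gives [(5R,6R)-5-[(tert-butyldimethylsilyl)oxy]-6-[(4-methoxyphenyl)methoxy]cyclohexa-1,3-dien-1-yl]methanol F5. Hydroxyl-directed epoxidation (VO(acac)2, TBHP) anti to the C2 ether gives [(1S,2S,3R,6S)-3-[(tert-butyldimethylsilyl)oxy]-2-[(4-methoxyphenyl)methoxy]-7-oxabicyclo[4.1.0]hept-4-en-1-yl]methanol F6. TBAF/AcOH comes back to the route at 14.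

Step 2. The lipase may discriminate poorly between vinyl and isopropenyl, so that 4 would be recovered with too low an enantiomeric purity. The fallback resolves a propargylic analogue, which has a much larger size difference, and then reduces it. It sets out from 1: ethynylmagnesium bromide gives (±)-2-methylpent-1-en-4-yn-3-ol F7. The same lipase with vinyl acetate should acylate the (S)-enynol and leave (3R)-2-methylpent-1-en-4-yn-3-ol F8, which has the same spatial arrangement as 4 (the descriptor changes because ethynyl outranks isopropenyl). Semihydrogenation (H2, Pd/CaCO3 poisoned with Pb(OAc)2, quinoline) comes back to the route at 4.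

**Further compounds**

F1 | step 4 | (3S,6S,4Z)-2-methylocta-1,4,7-triene-3,6-diol | CC(=C)[C@@H](O)/C=C\[C@@H](O)C=C
F2 | step 4 | (1S,4R)-2-methylcyclohexa-2,5-diene-1,4-diol | CC1=C[C@H](O)C=C[C@@H]1O
F3 | step 7 | (3R,4S,5R,8S)-5-[(tert-butyldimethylsilyl)oxy]-4-[(4-methoxyphenyl)methoxy]-1-oxaspiro[2.5]oct-6-en-8-ol | C1O[C@]12[C@@H](OCc3ccc(OC)cc3)[C@H](O[Si](C)(C)C(C)(C)C)C=C[C@@H]2O
F4 | step 7 | (3S,4S,5R)-5-[(tert-butyldimethylsilyl)oxy]-4-[(4-methoxyphenyl)methoxy]-1-oxaspiro[2.5]oct-6-en-8-one | C1O[C@]12[C@@H](OCc3ccc(OC)cc3)[C@H](O[Si](C)(C)C(C)(C)C)C=CC2=O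
F5 | step 7 | [(5R,6R)-5-[(tert-butyldimethylsilyl)oxy]-6-[(4-methoxyphenyl)methoxy]cyclohexa-1,3-dien-1-yl]methanol | OCC1=CC=C[C@@H](O[Si](C)(C)C(C)(C)C)[C@@H]1OCc1ccc(OC)cc1
F6 | step 7 | [(1S,2S,3R,6S)-3-[(tert-butyldimethylsilyl)oxy]-2-[(4-methoxyphenyl)methoxy]-7-oxabicyclo[4.1.0]hept-4-en-1-yl]methanol | OC[C@]12O[C@H]1C=C[C@@H](O[Si](C)(C)C(C)(C)C)[C@@H]2OCc1ccc(OC)cc1
F7 | step 2 | (±)-2-methylpent-1-en-4-yn-3-ol | CC(=C)C(O)C#C
F8 | step 2 | (3R)-2-methylpent-1-en-4-yn-3-ol | CC(=C)[C@@H](O)C#C
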